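**Plan**

- Cuts (elemane numbering: C10 quaternary, C9 ring CH2, C8 ester carbinol, C7/C6 lactone fusion, C5 bearing the hydroxypropenyl group, C14 hydroxymethyl): the C8 ester; the lactone carbonyl C12 (C11–C12 and C12–O, by carbonylation); ring bonds C9–C10 and C6–C7 in one operation; then the O–C8 tether, C10=C1 and C5–C4.
- Enabling feature of the cyclohexane ring: C8, the oxygenated carbon between the two new bonds, is taken as a ketone. Its α-carbon C9 ends on the vinyl-bearing quaternary C10 (allyl transposition, Claisen). Its other α-carbon C7 carries a 1-substituted vinyl group next to the C6 carbinol (γ-bromo-enone dienolate plus aldehyde, Barbier).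
- Forward: (S)-butenolide → 2-methoxyoxolane carrying C5 and an exocyclic allylic alcohol (temporary ring masking the C6 aldehyde and the C14 hydroxyl) → ester → allyl dienyl ether → one-flask Claisen rearrangement / indium Barbier closure of the cyclohexanone (oxolane removed) → γ-lactone by carbonylation → ketone reduction → acylation → desilylation.
- Stereochemistry: C5 from cuprate addition trans to the butenolide substituent; C10 from Claisen attack anti to the C5 substituent on the oxolane; C6 and C7 from the all-equatorial chair closure; C8 from hydride delivered by the axial C14 hydroxyl; the (Z)-acyl group from syn hydroalumination of an ynoate.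

Key step: step 11

Remark on the chemistry: the acetal carbon of oxolanes 12, 13 and 18–21 is carried as a mixture of anomers, because it becomes the aldehyde carbon in step 11.

**Route**

Step 1
Reactants: 1 (5S)-5-(hydroxymethyl)furan-2(5H)-one
Product: 2 [(2S)-5-oxo-2,5-dihydrofuran-2-yl]methyl 2,2-dimethylpropanoate
Conditions: PivCl, pyridine, CH2Cl2, 0 °C
Reagents that add atoms: pivaloyl chloride, CC(C)(C)C(=O)Cl
Why: O-acylation of the primary alcohol gives a pivalate that survives the cuprate and enolate chemistry and is cleaved by the hydride of step 5 without a separate operation, the stereocentre being untouched.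

Step 2
Reactants: 3 2-bromoprop-2-en-1-ol
Product: 4 [(2-bromoprop-2-en-1-yl)oxy](tert-butyl)diphenylsilane
Conditions: TBDPSCl, imidazole, DMF, 25 °C
Reagents that add atoms: tert-butyl(chloro)diphenylsilane, CC(C)(C)[Si](Cl)(c1ccccc1)c1ccccc1
Why: Silyl ether formation protects the future C15 hydroxyl with a group that should last until step 19.

Step 3
Reactants: 4 [(2-bromoprop-2-en-1-yl)oxy](tert-butyl)diphenylsilane, 2 [(2S)-5-oxo-2,5-dihydrofuran-2-yl]methyl 2,2-dimethylpropanoate, 5 {[tert-butyl(dimethyl)silyl]oxy}acetaldehyde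
Product: 8 [(2S,3R)-4-(2-{[tert-butyl(dimethyl)silyl]oxy}-1-hydroxyethyl)-3-{3-[(tert-butyldiphenylsilyl)oxy]prop-1-en-2-yl}-5-oxooxolan-2-yl]methyl 2,2-dimethylpropanoate (epimer mixture at C4 plus the carbinol carbon), via lithium dialkenylcuprate 6 (not isolated), via lactone enolate 7 (not isolated)
Conditions: 4, t-BuLi, Et2O, −78 °C; CuI, −78 to −40 °C; then 2, −78 °C; then 5, −78 to −40 °C; aq. NH4Cl
Reagents that add atoms: none
Why: Tandem organocuprate conjugate addition–aldol, in which the alkenyl group should add to the butenolide on the face opposite the neighbouring acyloxymethyl group (1,2-induction from the ring stereocentre, setting the future C5) and the enolate is trapped by the aldehyde at centres that step 4 removes.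

Step 4
Reactants: 8 the aldol adduct of step 3
Product: 10 [(2S,3S,4E)-4-(2-{[tert-butyl(dimethyl)silyl]oxy}ethylidene)-3-{3-[(tert-butyldiphenylsilyl)oxy]prop-1-en-2-yl}-5-oxooxolan-2-yl]methyl 2,2-dimethylpropanoate, via secondary mesylate 9 (not isolated)
Conditions: MsCl, Et3N, CH2Cl2, 0 °C; then DBU, 25 °C
Reagents that add atoms: none
Why: Sulfonylation followed by E1cB elimination through the lactone enolate should give the conjugated alkylidene lactone (E isomer expected), whose geometry has no bearing on later stereochemistry.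

Step 5
Reactants: 10 the alkylidene lactone of step 4
Product: 11 (2S,3S,4E)-6-{[tert-butyl(dimethyl)silyl]oxy}-3-{3-[(tert-butyldiphenylsilyl)oxy]prop-1-en-2-yl}-4-(hydroxymethyl)hex-4-ene-1,2-diol
Conditions: i-Bu2AlH (excess), CH2Cl2, −78 to 0 °C; aq. potassium sodium tartrate
Reagents that add atoms: none
Why: 1,2-Hydride reduction opens the lactone to the allylic primary alcohol and the secondary alcohol and cleaves the pivalate at the same time, exposing the 1,2-diol without touching a stereocentre.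

Step 6
Reactants: 11 the triol of step 5
Product: 13 (2E)-2-[(4S)-4-{3-[(tert-butyldiphenylsilyl)oxy]prop-1-en-2-yl}-5-methoxyoxolan-3-ylidene]ethan-1-ol, via lactol 12 (not isolated)
Conditions: NaIO4, THF/aq. NaH2PO4–Na2HPO4 (pH 7), 0 °C; then PPTS, MeOH, 25 °C
Reagents that add atoms: methanol, CO
Why: Malaprade glycol cleavage gives the aldehyde, which should close at once onto the allylic hydroxyl as a five-membered lactol, and mild acid in methanol then forms the methyl acetal while cleaving the primary TBS ether, so that aldehyde and C14 hydroxyl are tied in one temporary ring and the other allylic hydroxyl is free.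

Step 7
Reactants: 14 but-2-ynoic acid
Product: 15 (2Z)-3-bromobut-2-enoic acid
Conditions: 48% aq. HBr, 25 to 50 °C
Reagents that add atoms: hydrogen bromide, Br
Why: anti-Hydrobromination of the ynoic acid (bromide adds to the β-carbon) should give the (Z)-β-bromo acid.

Step 8
Reactants: 15 (2Z)-3-bromobut-2-enoic acid
Product: 16 (2Z)-3,4-dibromobut-2-enoic acid
Conditions: NBS, dibenzoyl peroxide (cat.), PhCF3, reflux
Reagents that add atoms: N-bromosuccinimide, O=C1CCC(=O)N1Br
Why: Wohl–Ziegler radical bromination at the only allylic C–H position installs the allylic bromide needed for the Barbier closure.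

Step 9
Reactants: 16 (2Z)-3,4-dibromobut-2-enoic acid, 13 the allylic alcohol of step 6
Product: 18 (2E)-2-[(4S)-4-{3-[(tert-butyldiphenylsilyl)oxy]prop-1-en-2-yl}-5-methoxyoxolan-3-ylidene]ethyl (2Z)-3,4-dibromobut-2-enoate, via acid chloride 17 (not isolated)
Conditions: (COCl)2, DMF (cat.), CH2Cl2, 0 °C; evaporate; then 13, 2,6-lutidine, CH2Cl2, −20 to 0 °C
Reagents that add atoms: none
Why: Acylation of the primary allylic alcohol by the acid chloride under a hindered base (to avoid addition–elimination at the β-bromoacrylate) joins the two fragments through the oxygen that becomes the Claisen tether.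

Step 10
Reactants: 18 the ester of step 9
Product: 19 tert-butyl{[2-((3S,4E)-4-{2-[((3Z)-4,5-dibromopenta-1,3-dien-2-yl)oxy]ethylidene}-2-methoxyoxolan-3-yl)prop-2-en-1-yl]oxy}diphenylsilane
Conditions: Cp2TiMe2, toluene/THF, 60 °C, dark; filtration through basic Al2O3
Reagents that add atoms: dimethyltitanocene, C[Ti](C)(C1C=CC=C1)C1C=CC=C1
Why: Petasis methylenation of the only carbonyl group turns the ester into a 1,1-disubstituted enol ether under neutral conditions, giving the allyl 2-dienyl ether with acetal, silyl ether and halides intact.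

Step 11
Reactants: 19 the allyl dienyl ether of step 10
Product: 22 (2S,3R,4S,5R)-2-(1-bromoethenyl)-4-{3-[(tert-butyldiphenylsilyl)oxy]prop-1-en-2-yl}-5-ethenyl-3-hydroxy-5-(hydroxymethyl)cyclohexan-1-one, via Claisen ketone 20 (not isolated), via lactol 21 (not isolated)
Conditions: toluene (0.01 M), 110 °C; cool; then THF, 0.2 M aq. HCl, In powder, 25 °C, same flask
Reagents that add atoms: water, O
Why: On heating, 19 should undergo a Claisen [3,3] rearrangement in which the enol-ether CH2 (C9) bonds to the fully substituted allyl terminus (C10) and the allyl unit is transposed into the vinyl group, giving ketone 20; aqueous acid then releases lactol 21, indium metal inserts into the allylic C–Br bond, and the indium dienolate adds through the carbon α to the ketone (C7) to the open-chain aldehyde (C6), forming the second C–C bond. The closest known reaction types are the Claisen rearrangement of allyl 2-alkoxydienyl ethers made by ester methylenation and the aqueous indium Barbier reaction of 2-bromoallyl and γ-bromo-enone halides (vinylogous Reformatsky) with unprotected lactols. One ring is closed, the cyclohexanone, by a 6-exo-trig addition to the aldehyde (enolendo for the nucleophile), while the temporary oxolane is opened and returns the C14 hydroxyl. C10 is set in the rearrangement by the oxolane ring, the enol-ether terminus adding to the exocyclic alkene on the face anti to the alkenyl substituent on the neighbouring ring carbon C5. C6 and C7 are set in a chair-like, indium-bridged transition state in which the C5 substituent, the forming C6–O bond, the bromovinyl group on C7 and the vinyl group on C10 are all equatorial. The step needs insertion at the allylic and not a vinylic C–Br bond, which the allylic position γ to the carbonyl secures, and attack through C7 and not the CH2 terminus, which the six- against eight-membered ring size secures.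

Step 12
Reactants: 22 the cyclohexanone of step 11
Product: 23 (3aS,6R,7S,7aR)-7-{3-[(tert-butyldiphenylsilyl)oxy]prop-1-en-2-yl}-6-ethenyl-6-(hydroxymethyl)-3-methylidenetetrahydro-1-benzofuran-2,4(3H,5H)-dione
Conditions: PdCl2(PPh3)2 (cat.), CO (1 atm), NaOAc, THF, 45 °C
Reagents that add atoms: carbon monoxide, [C-]#[O+]
Why: Palladium-catalysed carbonylative lactonisation of the 2-bromo homoallylic alcohol (oxidative addition of zerovalent palladium to the vinyl bromide, CO insertion, acyl capture by the adjacent equatorial hydroxyl) should close the trans-fused α-methylene γ-lactone, the weak base being chosen to avoid isomerisation at the carbon α to the ketone.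

Step 13
Reactants: 23 the keto lactone of step 12
Product: 24 (3aR,4S,6R,7S,7aR)-7-{3-[(tert-butyldiphenylsilyl)oxy]prop-1-en-2-yl}-6-ethenyl-4-hydroxy-6-(hydroxymethyl)-3-methylidenehexahydro-1-benzofuran-2(3H)-one
Conditions: Me4NBH(OAc)3, MeCN/AcOH, −20 °C
Reagents that add atoms: none
Why: Hydroxyl-directed reduction of Evans–Saksena type, in which the axial hydroxymethyl group binds boron and delivers hydride to the same face of the ketone, should give the equatorial 4S alcohol, and the mild acetoxyborohydride leaves the α-methylene lactone alone.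

Step 14
Reactants: 24 the diol of step 13
Product: 25 (3aR,4S,6R,7S,7aR)-6-({[tert-butyl(dimethyl)silyl]oxy}methyl)-7-{3-[(tert-butyldiphenylsilyl)oxy]prop-1-en-2-yl}-6-ethenyl-4-hydroxy-3-methylidenehexahydro-1-benzofuran-2(3H)-one
Conditions: TBSCl, imidazole, CH2Cl2, 0 °C
Reagents that add atoms: tert-butyl(chloro)dimethylsilane, CC(C)(C)[Si](C)(C)Cl
Why: Silylation should select the primary hydroxyl over the flanked secondary one, leaving only the C8 hydroxyl free for acylation.

Step 15
Reactants: 26 methyl but-2-ynoate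
Product: 28 methyl (2Z)-2-(hydroxymethyl)but-2-enoate, via vinylalane 27 (not isolated)
Conditions: i-Bu2AlH, HMPA, THF, 0 °C; then CH2O (gas), 0 to 25 °C; aq. HCl
Reagents that add atoms: formaldehyde, C=O
Why: syn-Hydroalumination of the ynoate (hydride to the β-carbon, aluminium to the α-carbon) and hydroxymethylation of the vinylalane with retention should give the enoate with methyl and ester cis.

Step 16
Reactants: 28 methyl (2Z)-2-(hydroxymethyl)but-2-enoate
Product: 29 methyl (2Z)-2-({[tert-butyl(dimethyl)silyl]oxy}methyl)but-2-enoate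
Conditions: TBSCl, imidazole, DMF, 25 °C
Reagents that add atoms: tert-butyl(chloro)dimethylsilane, CC(C)(C)[Si](C)(C)Cl
Why: Silyl ether formation blocks the side-chain hydroxyl so that the acid cannot acylate itself in step 18.

Step 17
Reactants: 29 the silyl ether of step 16
Product: 30 (2Z)-2-({[tert-butyl(dimethyl)silyl]oxy}methyl)but-2-enoic acid
Conditions: LiOH, THF/MeOH/H2O, 25 °C; then 1 M HCl to pH 3, 0 °C
Reagents that add atoms: lithium hydroxide, [Li+].[OH-]
Why: Ester saponification under mild conditions should free the acid without loss of the silyl ether or of the alkene geometry.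

Step 18
Reactants: 30 the acid of step 17, 25 the alcohol of step 14
Product: 32 (3aR,4S,6R,7S,7aR)-6-({[tert-butyl(dimethyl)silyl]oxy}methyl)-7-{3-[(tert-butyldiphenylsilyl)oxy]prop-1-en-2-yl}-6-ethenyl-3-methylidene-2-oxooctahydro-1-benzofuran-4-yl (2Z)-2-({[tert-butyl(dimethyl)silyl]oxy}methyl)but-2-enoate, via mixed anhydride 31 (not isolated)
Conditions: 2,4,6-trichlorobenzoyl chloride, Et3N, THF, 0 °C; then 25, DMAP, toluene, 25 °C
Reagents that add atoms: none
Why: Yamaguchi esterification through the mixed anhydride should acylate the hindered secondary alcohol with retention at C8, and a small amount of DMAP limits Z-to-E isomerisation of the acyl group.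

Step 19
Reactants: 32 the tris-silyl ether of step 18
Product: 33 (3aR,4S,6R,7S,7aR)-6-ethenyl-6-(hydroxymethyl)-7-(3-hydroxyprop-1-en-2-yl)-3-methylidene-2-oxooctahydro-1-benzofuran-4-yl (2Z)-2-(hydroxymethyl)but-2-enoate
Conditions: HF·pyridine, pyridine, THF, 0 to 25 °C
Reagents that add atoms: none
Why: Buffered fluoride desilylation should remove all three silyl ethers without acyl migration, conjugate addition to the α-methylene lactone or change of alkene geometry.

**Compound list**

1 | (5S)-5-(hydroxymethyl)furan-2(5H)-one | O=C1C=C[C@@H](CO)O1 | starting material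
2 | [(2S)-5-oxo-2,5-dihydrofuran-2-yl]methyl 2,2-dimethylpropanoate | O=C1C=C[C@@H](COC(=O)C(C)(C)C)O1 | intermediate
3 | 2-bromoprop-2-en-1-ol | C=C(Br)CO | starting material
4 | [(2-bromoprop-2-en-1-yl)oxy](tert-butyl)diphenylsilane | C=C(Br)CO[Si](c1ccccc1)(c1ccccc1)C(C)(C)C | intermediate
5 | {[tert-butyl(dimethyl)silyl]oxy}acetaldehyde | O=CCO[Si](C)(C)C(C)(C)C | starting material
6 | lithium bis{3-[(tert-butyldiphenylsilyl)oxy]prop-1-en-2-yl}cuprate | [Li+].C=C(CO[Si](c1ccccc1)(c1ccccc1)C(C)(C)C)[Cu-]C(=C)CO[Si](c1ccccc1)(c1ccccc1)C(C)(C)C | intermediate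
7 | lithium enolate of the trans-4-alkenyl-5-(pivaloyloxymethyl) lactone (conjugate adduct of 6 and 2) | [Li+].[O-]C1=C[C@H](C(=C)CO[Si](c2ccccc2)(c2ccccc2)C(C)(C)C)[C@@H](COC(=O)C(C)(C)C)O1 | intermediate
8 | [(2S,3R)-4-(2-{[tert-butyl(dimethyl)silyl]oxy}-1-hydroxyethyl)-3-{3-[(tert-butyldiphenylsilyl)oxy]prop-1-en-2-yl}-5-oxooxolan-2-yl]methyl 2,2-dimethylpropanoate (epimer mixture at C4 and the carbinol carbon) | O=C1C(C(O)CO[Si](C)(C)C(C)(C)C)[C@H](C(=C)CO[Si](c2ccccc2)(c2ccccc2)C(C)(C)C)[C@@H](COC(=O)C(C)(C)C)O1 | intermediate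
9 | methanesulfonate of 8 at the side-chain carbinol | O=C1C(C(OS(C)(=O)=O)CO[Si](C)(C)C(C)(C)C)[C@H](C(=C)CO[Si](c2ccccc2)(c2ccccc2)C(C)(C)C)[C@@H](COC(=O)C(C)(C)C)O1 | intermediate
10 | [(2S,3S,4E)-4-(2-{[tert-butyl(dimethyl)silyl]oxy}ethylidene)-3-{3-[(tert-butyldiphenylsilyl)oxy]prop-1-en-2-yl}-5-oxooxolan-2-yl]methyl 2,2-dimethylpropanoate | O=C1/C(=C/CO[Si](C)(C)C(C)(C)C)[C@H](C(=C)CO[Si](c2ccccc2)(c2ccccc2)C(C)(C)C)[C@@H](COC(=O)C(C)(C)C)O1 | intermediate
11 | (2S,3S,4E)-6-{[tert-butyl(dimethyl)silyl]oxy}-3-{3-[(tert-butyldiphenylsilyl)oxy]prop-1-en-2-yl}-4-(hydroxymethyl)hex-4-ene-1,2-diol | OC/C(=C/CO[Si](C)(C)C(C)(C)C)[C@H](C(=C)CO[Si](c1ccccc1)(c1ccccc1)C(C)(C)C)[C@H](O)CO | intermediate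
12 | (3S,4E)-4-(2-{[tert-butyl(dimethyl)silyl]oxy}ethylidene)-3-{3-[(tert-butyldiphenylsilyl)oxy]prop-1-en-2-yl}oxolan-2-ol (anomer mixture) | OC1OC/C(=C/CO[Si](C)(C)C(C)(C)C)[C@@H]1C(=C)CO[Si](c1ccccc1)(c1ccccc1)C(C)(C)C | intermediate
13 | (2E)-2-[(4S)-4-{3-[(tert-butyldiphenylsilyl)oxy]prop-1-en-2-yl}-5-methoxyoxolan-3-ylidene]ethan-1-ol (anomer mixture) | COC1OC/C(=C/CO)[C@@H]1C(=C)CO[Si](c1ccccc1)(c1ccccc1)C(C)(C)C | intermediate
14 | but-2-ynoic acid | CC#CC(=O)O | starting material
15 | (2Z)-3-bromobut-2-enoic acid | O=C(O)/C=C(\Br)C | intermediate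
16 | (2Z)-3,4-dibromobut-2-enoic acid | O=C(O)/C=C(\Br)CBr | intermediate
17 | (2Z)-3,4-dibromobut-2-enoyl chloride | O=C(Cl)/C=C(\Br)CBr | intermediate
18 | (2E)-2-[(4S)-4-{3-[(tert-butyldiphenylsilyl)oxy]prop-1-en-2-yl}-5-methoxyoxolan-3-ylidene]ethyl (2Z)-3,4-dibromobut-2-enoate (anomer mixture) | COC1OC/C(=C/COC(=O)/C=C(\Br)CBr)[C@@H]1C(=C)CO[Si](c1ccccc1)(c1ccccc1)C(C)(C)C | intermediate
19 | tert-butyl{[2-((3S,4E)-4-{2-[((3Z)-4,5-dibromopenta-1,3-dien-2-yl)oxy]ethylidene}-2-methoxyoxolan-3-yl)prop-2-en-1-yl]oxy}diphenylsilane (anomer mixture) | COC1OC/C(=C/COC(=C)/C=C(\Br)CBr)[C@@H]1C(=C)CO[Si](c1ccccc1)(c1ccccc1)C(C)(C)C | intermediate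
20 | (3Z)-4,5-dibromo-1-[(3R,4S)-4-{3-[(tert-butyldiphenylsilyl)oxy]prop-1-en-2-yl}-3-ethenyl-5-methoxyoxolan-3-yl]pent-3-en-2-one (anomer mixture) | COC1OC[C@@](C=C)(CC(=O)/C=C(\Br)CBr)[C@@H]1C(=C)CO[Si](c1ccccc1)(c1ccccc1)C(C)(C)C | intermediate
21 | (3Z)-4,5-dibromo-1-[(3R,4S)-4-{3-[(tert-butyldiphenylsilyl)oxy]prop-1-en-2-yl}-3-ethenyl-5-hydroxyoxolan-3-yl]pent-3-en-2-one (anomer mixture) | OC1OC[C@@](C=C)(CC(=O)/C=C(\Br)CBr)[C@@H]1C(=C)CO[Si](c1ccccc1)(c1ccccc1)C(C)(C)C | intermediate
22 | (2S,3R,4S,5R)-2-(1-bromoethenyl)-4-{3-[(tert-butyldiphenylsilyl)oxy]prop-1-en-2-yl}-5-ethenyl-3-hydroxy-5-(hydroxymethyl)cyclohexan-1-one | C=C[C@]1(CO)CC(=O)[C@@H](C(Br)=C)[C@H](O)[C@H]1C(=C)CO[Si](c1ccccc1)(c1ccccc1)C(C)(C)C | intermediate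
23 | (3aS,6R,7S,7aR)-7-{3-[(tert-butyldiphenylsilyl)oxy]prop-1-en-2-yl}-6-ethenyl-6-(hydroxymethyl)-3-methylidenetetrahydro-1-benzofuran-2,4(3H,5H)-dione | C=C[C@]1(CO)CC(=O)[C@H]2C(=C)C(=O)O[C@@H]2[C@H]1C(=C)CO[Si](c1ccccc1)(c1ccccc1)C(C)(C)C | intermediate
24 | (3aR,4S,6R,7S,7aR)-7-{3-[(tert-butyldiphenylsilyl)oxy]prop-1-en-2-yl}-6-ethenyl-4-hydroxy-6-(hydroxymethyl)-3-methylidenehexahydro-1-benzofuran-2(3H)-one | C=C[C@]1(CO)C[C@H](O)[C@H]2C(=C)C(=O)O[C@@H]2[C@H]1C(=C)CO[Si](c1ccccc1)(c1ccccc1)C(C)(C)C | intermediate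
25 | (3aR,4S,6R,7S,7aR)-6-({[tert-butyl(dimethyl)silyl]oxy}methyl)-7-{3-[(tert-butyldiphenylsilyl)oxy]prop-1-en-2-yl}-6-ethenyl-4-hydroxy-3-methylidenehexahydro-1-benzofuran-2(3H)-one | C=C[C@]1(CO[Si](C)(C)C(C)(C)C)C[C@H](O)[C@H]2C(=C)C(=O)O[C@@H]2[C@H]1C(=C)CO[Si](c1ccccc1)(c1ccccc1)C(C)(C)C | intermediate
26 | methyl but-2-ynoate | CC#CC(=O)OC | starting material
27 | methyl (2E)-2-[bis(2-methylpropyl)alumanyl]but-2-enoate (methyl cis to the ester) | COC(=O)/C(=C\C)[Al](CC(C)C)CC(C)C | intermediate
28 | methyl (2Z)-2-(hydroxymethyl)but-2-enoate | COC(=O)/C(=C\C)CO | intermediate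
29 | methyl (2Z)-2-({[tert-butyl(dimethyl)silyl]oxy}methyl)but-2-enoate | COC(=O)/C(=C\C)CO[Si](C)(C)C(C)(C)C | intermediate
30 | (2Z)-2-({[tert-butyl(dimethyl)silyl]oxy}methyl)but-2-enoic acid | OC(=O)/C(=C\C)CO[Si](C)(C)C(C)(C)C | intermediate
31 | (2Z)-2-({[tert-butyl(dimethyl)silyl]oxy}methyl)but-2-enoic 2,4,6-trichlorobenzoic anhydride | O=C(OC(=O)c1c(Cl)cc(Cl)cc1Cl)/C(=C\C)CO[Si](C)(C)C(C)(C)C | intermediate
32 | (3aR,4S,6R,7S,7aR)-6-({[tert-butyl(dimethyl)silyl]oxy}methyl)-7-{3-[(tert-butyldiphenylsilyl)oxy]prop-1-en-2-yl}-6-ethenyl-3-methylidene-2-oxooctahydro-1-benzofuran-4-yl (2Z)-2-({[tert-butyl(dimethyl)silyl]oxy}methyl)but-2-enoate | C=C[C@]1(CO[Si](C)(C)C(C)(C)C)C[C@H](OC(=O)/C(=C\C)CO[Si](C)(C)C(C)(C)C)[C@H]2C(=C)C(=O)O[C@@H]2[C@H]1C(=C)CO[Si](c1ccccc1)(c1ccccc1)C(C)(C)C | intermediate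
33 | (3aR,4S,6R,7S,7aR)-6-ethenyl-6-(hydroxymethyl)-7-(3-hydroxyprop-1-en-2-yl)-3-methylidene-2-oxooctahydro-1-benzofuran-4-yl (2Z)-2-(hydroxymethyl)but-2-enoate | C=C[C@]1(CO)C[C@H](OC(=O)/C(=C\C)CO)[C@H]2C(=C)C(=O)O[C@@H]2[C@H]1C(=C)CO | target

**Summary**

Total step count: 19.
Longest linear sequence: 13 steps (steps 1, 3, 4, 5, 6, 9, 10, 11, 12, 13, 14, 18, 19).

Steps most likely to fail:

Step 11. The indium dienolate may be protonated, or may lose bromide to an allenyl ketone, before it closes the ring; the closure may go through the other aldehyde face; and facial control in the rearrangement may be incomplete. Fallback: from 19 the rearrangement is run alone and ketone 20 is isolated. The acetal is then hydrolysed with aqueous acetic acid to lactol 21. The ring is closed under anhydrous Nozaki–Hiyama–Kishi conditions (CrCl2, THF), in which the dienolate generated by divalent chromium adds through a closed chair transition state. The sequence comes back at 22 and makes no compound outside the list (F0).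

Step 10. The titanium methylidene may attack the allylic bromide or the conjugated alkene, and the dienyl ether may hydrolyse on isolation. Fallback (Carroll route, no methylenation): from 16 and 13, acid chloride 17 is condensed with Meldrum's acid (pyridine, CH2Cl2) to 5-[(2Z)-3,4-dibromo-1-hydroxybut-2-en-1-ylidene]-2,2-dimethyl-1,3-dioxane-4,6-dione F1. F1 is heated with 13 (toluene, 80 °C) to the allyl β-keto ester (2E)-2-[(4S)-4-{3-[(tert-butyldiphenylsilyl)oxy]prop-1-en-2-yl}-5-methoxyoxolan-3-ylidene]ethyl (4Z)-5,6-dibromo-3-oxohex-4-enoate F2. Thermal Carroll rearrangement of F2 with decarboxylation (xylene, 140 °C) should give ketone 20, where the route is rejoined at the second stage of step 11.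

Step 13. Facial control is lost if hydride is not delivered through the C14 hydroxyl (hemiketal formation or external attack). Fallback: from 23 the primary hydroxyl is silylated first (TBSCl, imidazole) to (3aS,6R,7S,7aR)-6-({[tert-butyl(dimethyl)silyl]oxy}methyl)-7-{3-[(tert-butyldiphenylsilyl)oxy]prop-1-en-2-yl}-6-ethenyl-3-methylidenetetrahydro-1-benzofuran-2,4(3H,5H)-dione F3. The ketone is reduced under Luche conditions (NaBH4, CeCl3·7H2O, MeOH, −78 °C), where the axial silyloxymethyl group should block axial attack and give the axial alcohol (3aR,4R,6R,7S,7aR)-6-({[tert-butyl(dimethyl)silyl]oxy}methyl)-7-{3-[(tert-butyldiphenylsilyl)oxy]prop-1-en-2-yl}-6-ethenyl-4-hydroxy-3-methylidenehexahydro-1-benzofuran-2(3H)-one F4. F4 is esterified with acid 30 under Mitsunobu conditions (PPh3, DIAD, THF) with inversion, which comes back at 32.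

**Further compounds**

F0 | step 11 | none | none
F1 | step 10 | 5-[(2Z)-3,4-dibromo-1-hydroxybut-2-en-1-ylidene]-2,2-dimethyl-1,3-dioxane-4,6-dione | CC1(C)OC(=O)C(=C(O)/C=C(\Br)CBr)C(=O)O1
F2 | step 10 | (2E)-2-[(4S)-4-{3-[(tert-butyldiphenylsilyl)oxy]prop-1-en-2-yl}-5-methoxyoxolan-3-ylidene]ethyl (4Z)-5,6-dibromo-3-oxohex-4-enoate | COC1OC/C(=C/COC(=O)CC(=O)/C=C(\Br)CBr)[C@@H]1C(=C)CO[Si](c1ccccc1)(c1ccccc1)C(C)(C)C
F3 | step 13 | (3aS,6R,7S,7aR)-6-({[tert-butyl(dimethyl)silyl]oxy}methyl)-7-{3-[(tert-butyldiphenylsilyl)oxy]prop-1-en-2-yl}-6-ethenyl-3-methylidenetetrahydro-1-benzofuran-2,4(3H,5H)-dione | C=C[C@]1(CO[Si](C)(C)C(C)(C)C)CC(=O)[C@H]2C(=C)C(=O)O[C@@H]2[C@H]1C(=C)CO[Si](c1ccccc1)(c1ccccc1)C(C)(C)C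
F4 | step 13 | (3aR,4R,6R,7S,7aR)-6-({[tert-butyl(dimethyl)silyl]oxy}methyl)-7-{3-[(tert-butyldiphenylsilyl)oxy]prop-1-en-2-yl}-6-ethenyl-4-hydroxy-3-methylidenehexahydro-1-benzofuran-2(3H)-one | C=C[C@]1(CO[Si](C)(C)C(C)(C)C)C[C@@H](O)[C@H]2C(=C)C(=O)O[C@@H]2[C@H]1C(=C)CO[Si](c1ccccc1)(c1ccccc1)C(C)(C)C
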